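## Retrosynthetic overview

1. Numbering of the target core: ring A = C9a–C1(=O)–C2=C3–C4(=O)–C4a; five-membered ring = C4a–C4b–C8a–C9–C9a; bridge = C4a–C10H2–C11(CH3)=C12H–C9; prenyl on C9a. Target 22 ⇐ dimethyl ether 20 (oxidative demethylation, reduction) ⇐ aldehyde 19 (Wittig) ⇐ tetracycle 17. The prenyl group is carried as a 2-silyloxyethyl chain so that the key step meets only one alkene.
2. Key disconnection, C10–C11 and C4a–C9a: 17 ⇐ linear 6-6-5 tricycle 16 (a 4-methylidene-3a-silyloxy-9-propynyl-cyclopenta[b]naphthalen-1-one) by a cationic gold-catalysed enyne cyclisation/semipinacol cascade. In one operation the six-membered ring B contracts to the five-membered ring, the cyclopentenone expands to ring A, and the bridged cyclohexene closes.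
3. Enabling feature: C4a–C9a is the central bond of the 1,4-dione O=C4–C4a–C9a–C1=O, and C4a also carries the aryl ring and the C10 methylene. A C4a=C10 alkene beside a C4 carbinol therefore becomes, when C10 attacks the alkyne carbon C11, a cation at C4a that pulls C9a over from C4 and leaves C4 as the ketone.
4. 16 ⇐ 12 by Nozaki–Hiyama–Kishi closure of ring B onto one carbonyl of a 2,2-disubstituted cyclopentane-1,3-dione, then O-silylation, dehydrogenation and alkyne methylation. 12 ⇐ propargylic acetate 7 + dione 11 by copper-catalysed asymmetric propargylic substitution, which sets C9; C9a follows from C9 in the ring closure and C4a from the bridge.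
5. Ring order: arene and cyclopentanedione are bought; ring B (step 7); then five-membered ring, ring A and bridged ring together (step 11); the hydroquinone is unveiled last.

Key step: step 11

Assumption: the sense of induction of the copper–pybox catalyst is not predicted here; the ligand enantiomer that gives the (R)-propargylic centre is to be used (both enantiomers are available).

## Route

Step 1
Reactants: 1 2-bromo-1,4-dimethoxybenzene
Product: 2 2-bromo-3,6-dimethoxybenzaldehyde
Conditions: LiN(i-Pr)2, THF, −78 °C; DMF, −78 °C to rt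
Reagents that add atoms: N,N-dimethylformamide (CN(C)C=O)
Why: Directed ortho-lithiation removes the hydrogen flanked by bromine and methoxy (the most acidic one; the amide base at low temperature should neither exchange the bromide nor form the aryne), and DMF formylates the aryllithium.

Step 2
Reactants: 2 2-bromo-3,6-dimethoxybenzaldehyde
Product: 3 2-ethenyl-3,6-dimethoxybenzaldehyde
Conditions: Bu3SnCH=CH2, Pd(PPh3)4 (5 mol %), toluene, 100 °C
Reagents that add atoms: tributyl(vinyl)stannane (C=C[Sn](CCCC)(CCCC)CCCC)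
Why: Stille coupling of the aryl bromide with the vinylstannane under neutral conditions that leave the aldehyde alone.

Step 3
Reactants: 3 2-ethenyl-3,6-dimethoxybenzaldehyde
Product: 5 2-(1-bromoethenyl)-3,6-dimethoxybenzaldehyde, via dibromide 4 (not isolated)
Conditions: Br2, CH2Cl2, −78 °C; then DBU, 0 °C to rt
Reagents that add atoms: bromine (BrBr)
Why: Bromine addition to the styrene followed by E2 dehydrobromination, in which DBU removes the acidic benzylic hydrogen and the primary bromide leaves, should give the 1-bromoethenyl arene; the formyl group deactivates the ring against bromination.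

Step 4
Reactants: 5 2-(1-bromoethenyl)-3,6-dimethoxybenzaldehyde
Product: 7 rac-1-[2-(1-bromoethenyl)-3,6-dimethoxyphenyl]prop-2-yn-1-yl acetate, via magnesium alkoxide 6 (not isolated)
Conditions: HC≡CMgBr, THF, −20 °C; then Ac2O, 0 °C to rt
Reagents that add atoms: ethynylmagnesium bromide (C#C[Mg]Br); acetic anhydride (CC(=O)OC(C)=O)
Why: Grignard 1,2-addition to the aldehyde and acylation of the alkoxide in the same flask; the carbinol centre is racemic, which does not matter because it is ionised in step 6.

Step 5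
Reactants: 8 cyclopentane-1,3-dione; 9 (tert-butyldimethylsilyloxy)acetaldehyde
Product: 11 2-[2-(tert-butyldimethylsilyloxy)ethyl]cyclopentane-1,3-dione, via alkylidene dione 10 (not isolated)
Conditions: Hantzsch ester, L-proline (20 mol %), CH2Cl2, rt
Reagents that add atoms: none
Why: Three-component reductive alkylation: proline-mediated Knoevenagel condensation and conjugate transfer hydrogenation of the alkylidene dione by the Hantzsch ester, which avoids O-alkylation and double alkylation.

Step 6
Reactants: 7 rac-1-[2-(1-bromoethenyl)-3,6-dimethoxyphenyl]prop-2-yn-1-yl acetate; 11 2-[2-(tert-butyldimethylsilyloxy)ethyl]cyclopentane-1,3-dione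
Product: 12 2-[(1R)-1-[2-(1-bromoethenyl)-3,6-dimethoxyphenyl]prop-2-yn-1-yl]-2-[2-(tert-butyldimethylsilyloxy)ethyl]cyclopentane-1,3-dione
Conditions: [Cu(MeCN)4]BF4 (5 mol %), 2,6-bis(4-phenyl-4,5-dihydrooxazol-2-yl)pyridine (6 mol %, enantiomer that gives the R centre), i-Pr2NEt, MeOH, −10 °C
Reagents that add atoms: none
Why: Copper-catalysed asymmetric propargylic substitution: the copper acetylide ionises to a copper allenylidene whose gamma carbon is attacked by the dione enolate on the face left open by the pybox ligand, so the catalyst sets the propargylic centre (R) from the racemic acetate, while the dione carbon, with two identical carbonyl arms, is not yet stereogenic.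

Step 7
Reactants: 12 (the dione of step 6)
Product: 13 (3aS,9R,9aS)-9a-[2-(tert-butyldimethylsilyloxy)ethyl]-9-ethynyl-3a-hydroxy-5,8-dimethoxy-4-methylidene-2,3,3a,4,9,9a-hexahydro-1H-cyclopenta[b]naphthalen-1-one (cis-fused; hydroxyl, side chain and ethynyl on one face)
Conditions: CrCl2 (5 equiv), NiCl2 (2 mol %), DMF, rt; aqueous work-up
Reagents that add atoms: none
Why: Intramolecular Nozaki–Hiyama–Kishi reaction (6-exo-trig): the alkenylchromium adds 1,2 to one ketone, the tether forces a cis ring fusion with the hydroxyl cis to the side chain, and the carbonyl attacked should be the one that lets the ethynyl group sit pseudo-axial, away from the ortho methoxy group (allylic 1,3-strain), which puts ethynyl and side chain on the same face and so fixes C3a and C9a relative to C9.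

Step 8
Reactants: 13 (the tricyclic hydroxy ketone)
Product: 14 (3aS,9R,9aS)-9a-[2-(tert-butyldimethylsilyloxy)ethyl]-9-ethynyl-5,8-dimethoxy-4-methylidene-3a-(triethylsilyloxy)-2,3,3a,4,9,9a-hexahydro-1H-cyclopenta[b]naphthalen-1-one
Conditions: Et3SiOTf, 2,6-lutidine, CH2Cl2, −78 to 0 °C
Reagents that add atoms: triethylsilyl trifluoromethanesulfonate (CC[Si](CC)(CC)OS(=O)(=O)C(F)(F)F)
Why: Silylation of the hindered tertiary alcohol with the silyl triflate; the silyl ether keeps the oxygen from adding to the alkyne later and is the group lost in the semipinacol step.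

Step 9
Reactants: 14 (the triethylsilyl ether)
Product: 15 (3aS,9R,9aS)-9a-[2-(tert-butyldimethylsilyloxy)ethyl]-9-ethynyl-5,8-dimethoxy-4-methylidene-3a-(triethylsilyloxy)-3a,4,9,9a-tetrahydro-1H-cyclopenta[b]naphthalen-1-one
Conditions: IBX, DMSO, 70 °C
Reagents that add atoms: none
Why: IBX dehydrogenation of the ketone to the enone; only C2–C3 can be desaturated because C9a is quaternary, and the terminal alkyne and silyl ethers are inert.

Step 10
Reactants: 15 (the enone with the terminal alkyne)
Product: 16 (3aS,9R,9aS)-9a-[2-(tert-butyldimethylsilyloxy)ethyl]-5,8-dimethoxy-4-methylidene-9-(prop-1-yn-1-yl)-3a-(triethylsilyloxy)-3a,4,9,9a-tetrahydro-1H-cyclopenta[b]naphthalen-1-one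
Conditions: LiN(SiMe3)2, THF, −78 °C; MeOTf, −78 to −40 °C
Reagents that add atoms: methyl trifluoromethanesulfonate (COS(=O)(=O)C(F)(F)F)
Why: Acetylide alkylation: after step 9 no enolisable hydrogen is left, so the amide base deprotonates the terminal alkyne (kinetically faster than the benzylic C9–H) and the acetylide is methylated at low temperature by the triflate.

Step 11
Reactants: 16 (the silyloxy enyne)
Product: 17 (4aR,9R,9aS)-9a-[2-(tert-butyldimethylsilyloxy)ethyl]-5,8-dimethoxy-11-methyl-4a,9a-dihydro-4a,9-prop[1]eno-9H-fluorene-1,4-dione (bridge C4a–C10H2–C11(CH3)=C12H–C9, syn to the C9a side chain)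
Conditions: [JohnPhosAu(NCMe)]SbF6 (5 mol %; JohnPhos = (2-biphenylyl)di-tert-butylphosphine), i-PrOH (2 equiv), CH2Cl2, 0 °C to rt
Reagents that add atoms: none
Why: The cationic monovalent gold complex binds the propynyl group, and the electron-rich 1,1-disubstituted alkene attacks the methyl-bearing alkyne carbon anti to gold through its CH2 terminus (7-endo-dig), which throws a three-carbon bridge across ring B and leaves the positive charge on the methylidene-bearing carbon (future C4a) next to the silyloxy carbon (future C4); the ring bond from that carbon to C9a, held parallel to the empty orbital by the bridge, then shifts to C4a while the silyloxy carbon becomes the C4 ketone (semipinacol), and silyl transfer to 2-propanol plus protodeauration free the catalyst. The closest known reaction type is the gold-catalysed carbocyclisation of silyloxy enynes that ends in a pinacol-type 1,2-shift, together with the ring-expanding cycloisomerisation of enynes that carry a 1-alkenyl cycloalkanol. Ring closures: the bridged cyclohexene (C4a, C10, C11, C12, C9, C9a) closes through the C10–C11 bond by the 7-endo-dig attack and becomes six-membered when C9a shifts; ring A forms by ring expansion of the cyclopentenone (five to six) and the five-membered ring by contraction of ring B (six to five), both through the same 1,2-shift. Stereocentres: C9a migrates with retention and, because its side chain lies on the ring face that carries the alkyne, ends with that chain syn to the new alkene bridge and C1 over the arene; C4a is new and can form in one configuration only, the one that the bridge from C9 allows; C9 is not touched. The step needs endo rather than 6-exo attack, which the substrate should secure by the pseudo-axial propynyl group pointing its outer carbon at the methylidene terminus and by the greater strain of the bicyclo[2.2.2] cation that exo attack would require, and it needs migration of C9a rather than of the vinylic C3, which is secured because only the ring bond to C9a is aligned with the cationic orbital in the bridged intermediate. Competing nucleophiles are removed beforehand: the tertiary oxygen is silylated and the prenyl alkene is still a silyloxyethyl chain, so no 1,6-enyne pathway is open.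

Step 12
Reactants: 17 (the tetracyclic silyl ether)
Product: 18 (4aR,9R,9aS)-9a-(2-hydroxyethyl)-5,8-dimethoxy-11-methyl-4a,9a-dihydro-4a,9-prop[1]eno-9H-fluorene-1,4-dione
Conditions: HF·pyridine, THF, 0 °C to rt
Reagents that add atoms: none
Why: Fluoride cleavage of the primary silyl ether under mildly acidic conditions that the enedione and the aryl methyl ethers tolerate.

Step 13
Reactants: 18 (the primary alcohol)
Product: 19 2-[(4aR,9R,9aS)-5,8-dimethoxy-11-methyl-1,4-dioxo-4a,9a-dihydro-4a,9-prop[1]eno-9H-fluoren-9a-yl]acetaldehyde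
Conditions: Dess–Martin periodinane, NaHCO3, CH2Cl2, rt
Reagents that add atoms: none
Why: Dess–Martin oxidation of the primary alcohol to the aldehyde under buffered, non-basic conditions.

Step 14
Reactants: 19 (the aldehyde)
Product: 20 (4aR,9R,9aS)-5,8-dimethoxy-11-methyl-9a-(3-methylbut-2-en-1-yl)-4a,9a-dihydro-4a,9-prop[1]eno-9H-fluorene-1,4-dione
Conditions: i-PrPPh3I, n-BuLi, THF, 0 °C; then 19, −78 to 0 °C
Reagents that add atoms: isopropyltriphenylphosphonium iodide (CC(C)[P+](c1ccccc1)(c1ccccc1)c1ccccc1.[I-])
Why: Wittig olefination with the non-stabilised isopropylidene ylide; the aldehyde should react far faster than the two hindered conjugated ketones, and one equivalent of ylide at low temperature limits addition to the enedione.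

Step 15
Reactants: 20 (the dimethyl ether)
Product: 22 (4aR,9R,9aS)-5,8-dihydroxy-11-methyl-9a-(3-methylbut-2-en-1-yl)-4a,9a-dihydro-4a,9-prop[1]eno-9H-fluorene-1,4-dione (CNP0166383.1), via quinone 21 (not isolated)
Conditions: (NH4)2Ce(NO3)6, MeCN/H2O, 0 °C; then Na2S2O4, EtOAc/H2O, rt
Reagents that add atoms: water (O)
Why: Oxidative demethylation of the 1,4-dimethoxyarene to the para-quinone by tetravalent cerium, then dithionite reduction to the hydroquinone; the ring A enedione has no aromatic driving force and should survive the brief biphasic reduction.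

## Compound list

1 | 2-bromo-1,4-dimethoxybenzene | COc1ccc(OC)c(Br)c1 | starting material
2 | 2-bromo-3,6-dimethoxybenzaldehyde | COc1ccc(OC)c(C=O)c1Br | intermediate
3 | 2-ethenyl-3,6-dimethoxybenzaldehyde | COc1ccc(OC)c(C=O)c1C=C | intermediate
4 | 2-(1,2-dibromoethyl)-3,6-dimethoxybenzaldehyde (racemic, not isolated) | COc1ccc(OC)c(C=O)c1C(Br)CBr | intermediate
5 | 2-(1-bromoethenyl)-3,6-dimethoxybenzaldehyde | COc1ccc(OC)c(C=O)c1C(Br)=C | intermediate
6 | bromomagnesium 1-[2-(1-bromoethenyl)-3,6-dimethoxyphenyl]prop-2-yn-1-olate (racemic, not isolated) | COc1ccc(OC)c(C(O[Mg]Br)C#C)c1C(Br)=C | intermediate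
7 | rac-1-[2-(1-bromoethenyl)-3,6-dimethoxyphenyl]prop-2-yn-1-yl acetate | COc1ccc(OC)c(C(OC(C)=O)C#C)c1C(Br)=C | intermediate
8 | cyclopentane-1,3-dione | O=C1CCC(=O)C1 | starting material
9 | (tert-butyldimethylsilyloxy)acetaldehyde | CC(C)(C)[Si](C)(C)OCC=O | starting material
10 | 2-[2-(tert-butyldimethylsilyloxy)ethylidene]cyclopentane-1,3-dione (not isolated) | CC(C)(C)[Si](C)(C)OCC=C1C(=O)CCC1=O | intermediate
11 | 2-[2-(tert-butyldimethylsilyloxy)ethyl]cyclopentane-1,3-dione | CC(C)(C)[Si](C)(C)OCCC1C(=O)CCC1=O | intermediate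
12 | 2-[(1R)-1-[2-(1-bromoethenyl)-3,6-dimethoxyphenyl]prop-2-yn-1-yl]-2-[2-(tert-butyldimethylsilyloxy)ethyl]cyclopentane-1,3-dione | C#C[C@H](c1c(OC)ccc(OC)c1C(Br)=C)C1(CCO[Si](C)(C)C(C)(C)C)C(=O)CCC1=O | intermediate
13 | (3aS,9R,9aS)-9a-[2-(tert-butyldimethylsilyloxy)ethyl]-9-ethynyl-3a-hydroxy-5,8-dimethoxy-4-methylidene-2,3,3a,4,9,9a-hexahydro-1H-cyclopenta[b]naphthalen-1-one | C#C[C@@H]1c2c(OC)ccc(OC)c2C(=C)[C@@]3(O)CCC(=O)[C@@]13CCO[Si](C)(C)C(C)(C)C | intermediate
14 | (3aS,9R,9aS)-9a-[2-(tert-butyldimethylsilyloxy)ethyl]-9-ethynyl-5,8-dimethoxy-4-methylidene-3a-(triethylsilyloxy)-2,3,3a,4,9,9a-hexahydro-1H-cyclopenta[b]naphthalen-1-one | C#C[C@@H]1c2c(OC)ccc(OC)c2C(=C)[C@@]3(O[Si](CC)(CC)CC)CCC(=O)[C@@]13CCO[Si](C)(C)C(C)(C)C | intermediate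
15 | (3aS,9R,9aS)-9a-[2-(tert-butyldimethylsilyloxy)ethyl]-9-ethynyl-5,8-dimethoxy-4-methylidene-3a-(triethylsilyloxy)-3a,4,9,9a-tetrahydro-1H-cyclopenta[b]naphthalen-1-one | C#C[C@@H]1c2c(OC)ccc(OC)c2C(=C)[C@@]3(O[Si](CC)(CC)CC)C=CC(=O)[C@@]13CCO[Si](C)(C)C(C)(C)C | intermediate
16 | (3aS,9R,9aS)-9a-[2-(tert-butyldimethylsilyloxy)ethyl]-5,8-dimethoxy-4-methylidene-9-(prop-1-yn-1-yl)-3a-(triethylsilyloxy)-3a,4,9,9a-tetrahydro-1H-cyclopenta[b]naphthalen-1-one | CC#C[C@@H]1c2c(OC)ccc(OC)c2C(=C)[C@@]3(O[Si](CC)(CC)CC)C=CC(=O)[C@@]13CCO[Si](C)(C)C(C)(C)C | intermediate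
17 | (4aR,9R,9aS)-9a-[2-(tert-butyldimethylsilyloxy)ethyl]-5,8-dimethoxy-11-methyl-4a,9a-dihydro-4a,9-prop[1]eno-9H-fluorene-1,4-dione | CC(C)(C)[Si](C)(C)OCC[C@@]12C(=O)C=CC(=O)[C@@]13CC(C)=C[C@@H]2c1c(OC)ccc(OC)c13 | intermediate
18 | (4aR,9R,9aS)-9a-(2-hydroxyethyl)-5,8-dimethoxy-11-methyl-4a,9a-dihydro-4a,9-prop[1]eno-9H-fluorene-1,4-dione | OCC[C@@]12C(=O)C=CC(=O)[C@@]13CC(C)=C[C@@H]2c1c(OC)ccc(OC)c13 | intermediate
19 | 2-[(4aR,9R,9aS)-5,8-dimethoxy-11-methyl-1,4-dioxo-4a,9a-dihydro-4a,9-prop[1]eno-9H-fluoren-9a-yl]acetaldehyde | O=CC[C@@]12C(=O)C=CC(=O)[C@@]13CC(C)=C[C@@H]2c1c(OC)ccc(OC)c13 | intermediate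
20 | (4aR,9R,9aS)-5,8-dimethoxy-11-methyl-9a-(3-methylbut-2-en-1-yl)-4a,9a-dihydro-4a,9-prop[1]eno-9H-fluorene-1,4-dione | CC(C)=CC[C@@]12C(=O)C=CC(=O)[C@@]13CC(C)=C[C@@H]2c1c(OC)ccc(OC)c13 | intermediate
21 | (4aS,9R,9aS)-11-methyl-9a-(3-methylbut-2-en-1-yl)-4a,9a-dihydro-4a,9-prop[1]eno-9H-fluorene-1,4,5,8-tetrone (same spatial arrangement as 20; the C4a descriptor changes by the sequence rule only; not isolated) | CC(C)=CC[C@@]12C(=O)C=CC(=O)[C@@]13CC(C)=C[C@@H]2C4=C3C(=O)C=CC4=O | intermediate
22 | (4aR,9R,9aS)-5,8-dihydroxy-11-methyl-9a-(3-methylbut-2-en-1-yl)-4a,9a-dihydro-4a,9-prop[1]eno-9H-fluorene-1,4-dione (CNP0166383.1) | CC(C)=CC[C@@]12C(=O)C=CC(=O)[C@@]13CC(C)=C[C@@H]2c1c(O)ccc(O)c13 | target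

## Summary

Total step count: 15. Longest linear sequence: 14 steps (steps 1–4 and 6–15); step 5 is a one-step branch.

Steps most likely to fail:

1. Step 11 (key step). What may go wrong: attack of the alkene on the inner alkyne carbon (6-exo), addition of the silyloxy oxygen to the activated alkyne, or failure of the strained bridge to form. The fallback is a carbonyl-initiated Prins–pinacol cascade that needs no π-acid and has only one electrophilic carbon; it sets out from 15 and comes back at 17. Ruthenium-catalysed anti-Markovnikov hydration of the terminal alkyne ([CpRu(MeCN)3]PF6 with a 2,2'-bipyridine ligand, H2O/NMP) should give aldehyde F1. Me2AlCl or SnCl4 at −78 °C should then make the methylidene attack the aldehyde and trigger the same 1,2-shift, giving the bridged secondary alcohol F2. Dess–Martin oxidation should give ketone F3, and kinetic enolisation on the less hindered C12 side (KN(SiMe3)2, PhNTf2) the enol triflate F4. Stille methylation (Me4Sn, Pd(PPh3)4, LiCl) then returns to 17.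

2. Step 7. What may go wrong: addition to the other of the two diastereotopic carbonyl groups, or protonation of the alkenylchromium before it adds. The fallback takes the choice of carbonyl away from the ring closure; it sets out from 12 and comes back at 13. A Corey–Bakshi–Shibata mono-reduction (oxazaborolidine enantiomer chosen to reduce the carbonyl that is to remain C1; a ketoreductase panel is the alternative) should give hydroxy ketone F5. The Nozaki–Hiyama–Kishi closure then has a single ketone to attack and should give diol F6. Dess–Martin oxidation of the secondary alcohol returns to 13.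

3. Step 6. What may go wrong: slow carbon–carbon bond formation at a carbon between two ortho substituents, O-propargylation of the dione, or erosion of enantioselectivity. The fallback runs the asymmetric step with the smaller ortho bromine and builds the bromoethenyl group afterwards; it sets out from 2 and comes back at 12. Ethynylmagnesium bromide and then acetic anhydride should give acetate F7. The same copper catalysis with 11 should give aryl bromide F8. Stille vinylation should give styrene F9, and bromine addition (dibromide F10, not isolated) followed by DBU returns to 12.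

## Further compounds

F1 | step 11 | (3aS,9R,9aS)-9a-[2-(tert-butyldimethylsilyloxy)ethyl]-5,8-dimethoxy-4-methylidene-9-(2-oxoethyl)-3a-(triethylsilyloxy)-3a,4,9,9a-tetrahydro-1H-cyclopenta[b]naphthalen-1-one | O=CC[C@@H]1c2c(OC)ccc(OC)c2C(=C)[C@@]3(O[Si](CC)(CC)CC)C=CC(=O)[C@@]13CCO[Si](C)(C)C(C)(C)C
F2 | step 11 | (4aR,9R,9aS)-9a-[2-(tert-butyldimethylsilyloxy)ethyl]-11-hydroxy-5,8-dimethoxy-4a,9a-dihydro-4a,9-propano-9H-fluorene-1,4-dione (either C11 epimer) | CC(C)(C)[Si](C)(C)OCC[C@@]12C(=O)C=CC(=O)[C@@]13CC(O)C[C@@H]2c1c(OC)ccc(OC)c13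
F3 | step 11 | (4aR,9R,9aS)-9a-[2-(tert-butyldimethylsilyloxy)ethyl]-5,8-dimethoxy-4a,9a-dihydro-4a,9-propano-9H-fluorene-1,4,11-trione | CC(C)(C)[Si](C)(C)OCC[C@@]12C(=O)C=CC(=O)[C@@]13CC(=O)C[C@@H]2c1c(OC)ccc(OC)c13
F4 | step 11 | (4aR,9R,9aS)-9a-[2-(tert-butyldimethylsilyloxy)ethyl]-5,8-dimethoxy-1,4-dioxo-4a,9a-dihydro-4a,9-prop[1]eno-9H-fluoren-11-yl trifluoromethanesulfonate | CC(C)(C)[Si](C)(C)OCC[C@@]12C(=O)C=CC(=O)[C@@]13CC(OS(=O)(=O)C(F)(F)F)=C[C@@H]2c1c(OC)ccc(OC)c13
F5 | step 7 | (2R)-2-[(1R)-1-[2-(1-bromoethenyl)-3,6-dimethoxyphenyl]prop-2-yn-1-yl]-2-[2-(tert-butyldimethylsilyloxy)ethyl]-3-hydroxycyclopentan-1-one (either C3 epimer) | C#C[C@H](c1c(OC)ccc(OC)c1C(Br)=C)[C@@]1(CCO[Si](C)(C)C(C)(C)C)C(=O)CCC1O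
F6 | step 7 | 1-hydroxy analogue of 13: 9a-[2-(tert-butyldimethylsilyloxy)ethyl]-9-ethynyl-5,8-dimethoxy-4-methylidene-2,3,3a,4,9,9a-hexahydro-1H-cyclopenta[b]naphthalene-1,3a-diol, same spatial arrangement at C3a, C9 and C9a as 13, either C1 epimer | C#C[C@@H]1c2c(OC)ccc(OC)c2C(=C)[C@@]3(O)CCC(O)[C@@]13CCO[Si](C)(C)C(C)(C)C
F7 | step 6 | rac-1-(2-bromo-3,6-dimethoxyphenyl)prop-2-yn-1-yl acetate | COc1ccc(OC)c(C(OC(C)=O)C#C)c1Br
F8 | step 6 | 2-[1-(2-bromo-3,6-dimethoxyphenyl)prop-2-yn-1-yl]-2-[2-(tert-butyldimethylsilyloxy)ethyl]cyclopentane-1,3-dione, same spatial arrangement at the propargylic carbon as 12 (descriptor S, because bromine raises the aryl priority) | C#C[C@H](c1c(OC)ccc(OC)c1Br)C1(CCO[Si](C)(C)C(C)(C)C)C(=O)CCC1=O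
F9 | step 6 | 2-[(1R)-1-(2-ethenyl-3,6-dimethoxyphenyl)prop-2-yn-1-yl]-2-[2-(tert-butyldimethylsilyloxy)ethyl]cyclopentane-1,3-dione | C#C[C@H](c1c(OC)ccc(OC)c1C=C)C1(CCO[Si](C)(C)C(C)(C)C)C(=O)CCC1=O
F10 | step 6 | 2-[(1R)-1-[2-(1,2-dibromoethyl)-3,6-dimethoxyphenyl]prop-2-yn-1-yl]-2-[2-(tert-butyldimethylsilyloxy)ethyl]cyclopentane-1,3-dione (either epimer at the dibromoethyl carbon, not isolated) | C#C[C@H](c1c(OC)ccc(OC)c1C(Br)CBr)C1(CCO[Si](C)(C)C(C)(C)C)C(=O)CCC1=O
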